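**Retrosynthetic overview**
- Target ⇐ one-pot saponification/desilylation; the isopropylidene ⇐ reductive carbonyl coupling of a C2 ketone with acetone.
- 8a-Methyl and the C1 propanoate ⇐ cuprate addition/Michael trapping on a bicyclic enone (sets the cis ring fusion and C1).
- Ar–CH2 bond (key bond) ⇐ palladium-catalysed reductive coupling of an aryl bromide with the tosylhydrazone of a neopentyl aldehyde.
- Ring C (the only ring built) ⇐ catalytic asymmetric Diels–Alder of a 1-vinylcyclohexene ketal (ring B, bought as cyclohexane-1,3-dione) with (E)-2-methylbut-2-enal (sets C4a, C5, C6).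
- Aryl bromide ⇐ hydroquinone (methylation, ortho-formylation, reduction, bromination, silylation).

Conventions: bicyclic compounds carry the naphthalene locants of the target (C1 bears the propanoate, C2 the isopropylidene, C4a is the ring-fusion CH, C5 the quaternary carbon, C6 the CHCH3, C8a the second ring-fusion carbon). Ar = 2-(tert-butyldimethylsilyloxy)-5-methoxy-3-methylphenyl. The SMILES strings are authoritative for configuration.
Assumption: in step 4 the catalyst antipode is the one that sends the diene to the Re face of C2 of the enal; it is written here as the (S)-prolinol-derived catalyst, and its mirror image would be used if the facial sense proves opposite.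

**Step 1**
Reactants: 1 cyclohexane-1,3-dione
Product: 2 3-chlorocyclohex-2-en-1-one
Conditions: (COCl)2, DMF (cat.), CH2Cl2, 0 °C to rt
Reagents that add atoms: oxalyl chloride, ClC(=O)C(=O)Cl
Why: Vilsmeier-type chlorodehydroxylation of the enol form of the 1,3-diketone gives the vinylogous acid chloride.

**Step 2**
Reactants: 2 3-chlorocyclohex-2-en-1-one; 3 potassium vinyltrifluoroborate
Product: 4 3-ethenylcyclohex-2-en-1-one
Conditions: Pd(OAc)2 (2 mol %), SPhos (4 mol %), Cs2CO3, THF/H2O, 65 °C
Reagents that add atoms: none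
Why: Suzuki–Miyaura coupling, in which the β-chloroenone behaves as an activated vinyl chloride and the trifluoroborate is a stable vinyl donor.

**Step 3**
Reactants: 4 3-ethenylcyclohex-2-en-1-one
Product: 5 7-ethenyl-1,4-dioxaspiro[4.5]dec-7-ene
Conditions: HOCH2CH2OH, p-TsOH (cat.), benzene, reflux, Dean–Stark
Reagents that add atoms: ethane-1,2-diol, OCCO
Why: acid-catalysed ketalisation with the usual shift of the ring double bond to the β,γ position (α-protonation of the intermediate trienol ether), which gives an achiral 1-vinylcyclohexene diene with the ketone masked.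

**Step 4**
Reactants: 5 7-ethenyl-1,4-dioxaspiro[4.5]dec-7-ene; 6 (E)-2-methylbut-2-enal
Product: 7 aldehyde cycloadduct (2,2-ethylenedioxy-5,6-dimethyl-1,2,3,4,4a,5,6,7-octahydronaphthalene-5-carbaldehyde; C8=C8a alkene; H-4a/5-CH3/6-CH3 on one face and CHO on the other)
Conditions: (S)-B-(o-tolyl)-diphenylprolinol oxazaborolidinium triflimide (20 mol %), CH2Cl2, −78 to −40 °C
Reagents that add atoms: none
Why: catalytic asymmetric Diels–Alder reaction, in which the ring terminus of the diene bonds to the formyl-bearing carbon ("ortho" mode) through an endo-formyl transition state so that H-4a ends up cis to the 5-methyl, the E geometry of 6 fixes 5-CH3 and 6-CH3 cis, and the catalyst exposes the Re face of C2 of the enal, which sets C4a, C5 and C6 in the absolute sense shown.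

**Step 5**
Reactants: 7 aldehyde cycloadduct
Product: 8 (E)-N-tosylhydrazone of 7
Conditions: TsNHNH2, MeOH, rt
Reagents that add atoms: 4-methylbenzenesulfonohydrazide, Cc1ccc(cc1)S(=O)(=O)NN
Why: hydrazone condensation of the non-enolisable neopentyl aldehyde under neutral conditions that leave the ketal untouched.

**Step 6**
Reactants: 9 hydroquinone
Product: 10 4-methoxyphenol
Conditions: MeOH, H2SO4, NaNO2 (cat.), rt
Reagents that add atoms: methanol, CO
Why: nitrite-catalysed selective mono-etherification of hydroquinone, which stops at the monomethyl ether.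

**Step 7**
Reactants: 10 4-methoxyphenol
Product: 11 2-hydroxy-5-methoxybenzaldehyde
Conditions: MgCl2, Et3N, (CH2O)n, MeCN, reflux
Reagents that add atoms: formaldehyde (as paraformaldehyde), C=O
Why: magnesium phenoxide-directed ortho-formylation (Casnati–Skattebøl type), exclusively ortho to the hydroxyl group.

**Step 8**
Reactants: 11 2-hydroxy-5-methoxybenzaldehyde
Product: 12 4-methoxy-2-methylphenol
Conditions: H2 (4 atm), Pd/C (10 wt % palladium on carbon), AcOH, HCl (cat.), 40 °C
Reagents that add atoms: none
Why: catalytic hydrogenation/benzylic hydrogenolysis of the electron-rich salicylaldehyde takes the formyl group down to methyl.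

**Step 9**
Reactants: 12 4-methoxy-2-methylphenol
Product: 13 2-bromo-4-methoxy-6-methylphenol
Conditions: NBS, i-Pr2NH (10 mol %), CH2Cl2, 0 °C
Reagents that add atoms: N-bromosuccinimide, O=C1CCC(=O)N1Br
Why: amine-promoted electrophilic ortho-bromination of the free phenol at the only open position ortho to OH.

**Step 10**
Reactants: 13 2-bromo-4-methoxy-6-methylphenol
Product: 14 (2-bromo-4-methoxy-6-methylphenoxy)(tert-butyl)dimethylsilane
Conditions: TBSCl, imidazole, DMF, rt
Reagents that add atoms: tert-butyldimethylsilyl chloride, CC(C)(C)[Si](C)(C)Cl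
Why: standard silylation, giving a phenol ether that survives weak base, dilute acid, cuprates and low-valent titanium and falls off under the final hydroxide conditions.

**Step 11**
Reactants: 8 (E)-N-tosylhydrazone of 7; 14 (2-bromo-4-methoxy-6-methylphenoxy)(tert-butyl)dimethylsilane
Product: 18 conjugated enone (5-(ArCH2)-5,6-dimethyl-4,4a,5,6,7,8-hexahydronaphthalen-2(3H)-one; C1=C8a alkene), via diazoalkane 15 (not isolated), via coupled ketal 16 (not isolated), via deconjugated ketone 17 (not isolated)
Conditions: NaH, THF, 0 °C; then 14, Pd2(dba)3 (2.5 mol %), XPhos (10 mol %), HCO2Na, Bu4NCl, 1,4-dioxane, 90 °C; then 2 M HCl, THF, rt, short contact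
Reagents that add atoms: water, O
Why: Proposed new method: a formate-terminated (reductive) Barluenga-type coupling of an aryl bromide with an aliphatic aldehyde tosylhydrazone that has a quaternary α-carbon, in which zerovalent palladium inserts into the C–Br bond of 14, the arylpalladium bromide (divalent palladium) captures diazoalkane 15 released from the hydrazone sodium salt, aryl migration to the carbene carbon gives a benzylic alkylpalladium that has no β-hydrogen (C5 is quaternary) and is therefore intercepted by formate (loss of CO2, then C–H reductive elimination) to form the ArCH2–C5 bond of 16, after which brief dilute acid unmasks the ketone and moves the double bond into conjugation under kinetic conditions so that the γ-hydrogen at C4a is not equilibrated; the closest known reactions are the palladium-catalysed tosylhydrazone/aryl halide coupling to alkenes and its hydride-terminated variants with aryl ketone hydrazones; no stereocentre is formed.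

**Step 12**
Reactants: 18 conjugated enone; 19 methyl acrylate
Product: 21 keto ester (methyl 3-[5-(ArCH2)-5,6,8a-trimethyl-2-oxodecahydronaphthalen-1-yl]propanoate; H-4a/8a-CH3/C1 chain on one face), via lithium enolate 20 (not isolated)
Conditions: Me2CuLi (from MeLi and CuI), Et2O, −40 to 0 °C; then THF, DMPU, methyl acrylate, −78 °C; AcOH, −78 °C
Reagents that add atoms: methyllithium, C[Li] (delivered as lithium dimethylcuprate, [Li+].C[Cu-]C)
Why: organocuprate 1,4-addition followed by Michael trapping, in which methyl adds to C8a on the face of H-4a (the normal cis-fused outcome for octalones of this type, the opposite face being screened by the arylmethyl group 1,3 to C8a) and the regiodefined enolate 20 then attacks methyl acrylate at C1 axially and anti to the C8a–C8 ring bond, i.e. cis to the new 8a-methyl, with a cold acidic quench to prevent equilibration at C1.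

**Step 13**
Reactants: 21 keto ester; 22 acetone
Product: 23 isopropylidene ester (methyl 3-[5-(ArCH2)-5,6,8a-trimethyl-2-(propan-2-ylidene)decahydronaphthalen-1-yl]propanoate)
Conditions: TiCl4, Zn, pyridine, THF, reflux; slow addition of 21 and acetone (6 equiv)
Reagents that add atoms: none
Why: McMurry cross-coupling, in which low-valent titanium couples the hindered ketone with excess acetone and deoxygenates the pinacolate to the tetrasubstituted alkene under non-basic conditions that do not epimerise C1 and tolerate the ester and the aryl silyl ether.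

**Step 14**
Reactants: 23 isopropylidene ester
Product: 24 3-[(1S,4aS,5S,6R,8aR)-5-[(2-hydroxy-5-methoxy-3-methylphenyl)methyl]-5,6,8a-trimethyl-2-(propan-2-ylidene)decahydronaphthalen-1-yl]propanoic acid
Conditions: LiOH, THF/MeOH/H2O (degassed), 40 °C; then 1 M HCl to pH 4, 0 °C
Reagents that add atoms: lithium hydroxide, [Li+].[OH-]
Why: saponification of the methyl ester with concurrent hydroxide cleavage of the phenolic silyl ether, and a cold mild acidification that avoids lactonisation onto the tetrasubstituted alkene.

**Compound list**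
1 | cyclohexane-1,3-dione | O=C1CCCC(=O)C1 | starting material
2 | 3-chlorocyclohex-2-en-1-one | O=C1C=C(Cl)CCC1 | intermediate
3 | potassium vinyltrifluoroborate | [K+].C=C[B-](F)(F)F | starting material
4 | 3-ethenylcyclohex-2-en-1-one | C=CC1=CC(=O)CCC1 | intermediate
5 | 7-ethenyl-1,4-dioxaspiro[4.5]dec-7-ene | C=CC1=CCCC2(C1)OCCO2 | intermediate
6 | (E)-2-methylbut-2-enal | C/C=C(\C)C=O | starting material
7 | 2,2-ethylenedioxy-5,6-dimethyl-1,2,3,4,4a,5,6,7-octahydronaphthalene-5-carbaldehyde (C8=C8a; H-4a, 5-CH3, 6-CH3 cis; CHO trans to H-4a) | O=C[C@]1(C)[C@@H]2CCC3(OCCO3)CC2=CC[C@H]1C | intermediate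
8 | (E)-N-tosylhydrazone of 7 | Cc1ccc(cc1)S(=O)(=O)N/N=C/[C@]1(C)[C@@H]2CCC3(OCCO3)CC2=CC[C@H]1C | intermediate
9 | hydroquinone | Oc1ccc(O)cc1 | starting material
10 | 4-methoxyphenol | COc1ccc(O)cc1 | intermediate
11 | 2-hydroxy-5-methoxybenzaldehyde | COc1ccc(O)c(C=O)c1 | intermediate
12 | 4-methoxy-2-methylphenol | COc1ccc(O)c(C)c1 | intermediate
13 | 2-bromo-4-methoxy-6-methylphenol | COc1cc(C)c(O)c(Br)c1 | intermediate
14 | (2-bromo-4-methoxy-6-methylphenoxy)(tert-butyl)dimethylsilane | COc1cc(C)c(O[Si](C)(C)C(C)(C)C)c(Br)c1 | intermediate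
15 | 5-(diazomethyl) analogue of 7 (diazoalkane, not isolated) | [N-]=[N+]=C[C@]1(C)[C@@H]2CCC3(OCCO3)CC2=CC[C@H]1C | intermediate
16 | 5-(ArCH2)-2,2-ethylenedioxy-5,6-dimethyl-1,2,3,4,4a,5,6,7-octahydronaphthalene (coupled ketal, not isolated) | COc1cc(C)c(O[Si](C)(C)C(C)(C)C)c(C[C@]2(C)[C@@H]3CCC4(OCCO4)CC3=CC[C@H]2C)c1 | intermediate
17 | 5-(ArCH2)-5,6-dimethyl-3,4,4a,5,6,7-hexahydronaphthalen-2(1H)-one (C8=C8a, not isolated) | COc1cc(C)c(O[Si](C)(C)C(C)(C)C)c(C[C@]2(C)[C@@H]3CCC(=O)CC3=CC[C@H]2C)c1 | intermediate
18 | 5-(ArCH2)-5,6-dimethyl-4,4a,5,6,7,8-hexahydronaphthalen-2(3H)-one (C1=C8a) | COc1cc(C)c(O[Si](C)(C)C(C)(C)C)c(C[C@]2(C)[C@@H]3CCC(=O)C=C3CC[C@H]2C)c1 | intermediate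
19 | methyl acrylate | C=CC(=O)OC | starting material
20 | lithium 5-(ArCH2)-5,6,8a-trimethyl-3,4,4a,5,6,7,8,8a-octahydronaphthalen-2-olate (not isolated) | COc1cc(C)c(O[Si](C)(C)C(C)(C)C)c(C[C@]2(C)[C@@H]3CCC([O-])=C[C@]3(C)CC[C@H]2C)c1.[Li+] | intermediate
21 | methyl 3-[5-(ArCH2)-5,6,8a-trimethyl-2-oxodecahydronaphthalen-1-yl]propanoate | COc1cc(C)c(O[Si](C)(C)C(C)(C)C)c(C[C@]2(C)[C@@H]3CCC(=O)[C@@H](CCC(=O)OC)[C@]3(C)CC[C@H]2C)c1 | intermediate
22 | acetone | CC(C)=O | starting material
23 | methyl 3-[5-(ArCH2)-5,6,8a-trimethyl-2-(propan-2-ylidene)decahydronaphthalen-1-yl]propanoate | COc1cc(C)c(O[Si](C)(C)C(C)(C)C)c(C[C@]2(C)[C@@H]3CCC(=C(C)C)[C@@H](CCC(=O)OC)[C@]3(C)CC[C@H]2C)c1 | intermediate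
24 | 3-[(1S,4aS,5S,6R,8aR)-5-[(2-hydroxy-5-methoxy-3-methylphenyl)methyl]-5,6,8a-trimethyl-2-(propan-2-ylidene)decahydronaphthalen-1-yl]propanoic acid | COc1cc(C)c(O)c(C[C@]2(C)[C@@H]3CCC(=C(C)C)[C@@H](CCC(=O)O)[C@]3(C)CC[C@H]2C)c1 | target

**Step count**
Total step count: 14.
Longest linear sequence: 9 steps (steps 1–5, then 11–14; the aryl branch, steps 6–10 then 11–14, is equally long).

**Steps most likely to fail**

Step 11 (the proposed new coupling). The reductive termination may lose to hydrodebromination of 14 or to azine formation from 15. A second hazard is epimerisation at C4a if the acid treatment is prolonged. The fallback uses known chemistry and sets out from 7. Reduction with NaBH4 in MeOH at 0 °C gives the neopentyl alcohol F3. Iodination with I2, PPh3 and imidazole in toluene at 80 °C gives the neopentyl iodide F4. Iodine–lithium exchange with t-BuLi in Et2O at −78 °C followed by ZnCl2 gives the alkylzinc chloride F5, which cannot undergo β-hydride elimination. Negishi coupling of F5 with 14 (Pd(OAc)2, SPhos, THF, 50 °C) returns to the route at 16, which takes the acid treatment of step 11 on to 18.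

Step 4 (asymmetric Diels–Alder with a hindered α,β-disubstituted enal). Conversion, the "ortho"/endo preference or the enantioselectivity may fall short. The fallback sets out from 5 and 6. A stoichiometric achiral Lewis acid (MeAlCl2, CH2Cl2, −78 to −20 °C) gives the endo adduct as the racemic aldehyde F1. Condensation with TsNHNH2 gives the crystalline racemic tosylhydrazone F2. Preparative SFC on a chiral stationary phase separates the enantiomers, and the matching one is 8, where the route is rejoined.

Step 13 (mixed McMurry coupling of a hindered α-branched ketone). Pinacol-stage stalling, homocoupling or ester reduction could occur. The fallback sets out from 21. Kinetic enolisation away from C1 with KN(SiMe3)2 and trapping with PhNTf2 (THF, −78 °C) gives the enol triflate F6 (C2=C3). Suzuki coupling with potassium isopropenyltrifluoroborate (PdCl2(dppf), Cs2CO3, THF/H2O, 60 °C) gives the 1,3-diene F7. 1,4-Hydrogenation with H2 (50 atm) and (naphthalene)Cr(CO)3 in acetone at 45 °C delivers hydrogen to C3 and the terminal CH2 and returns to the route at 23.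

**Further compounds**
F1 | step 4 | racemic 7 (7 and its mirror image, 1:1) | O=C[C@]1(C)[C@@H]2CCC3(OCCO3)CC2=CC[C@H]1C.O=C[C@@]1(C)[C@H]2CCC3(OCCO3)CC2=CC[C@@H]1C
F2 | step 4 | racemic 8 (8 and its mirror image, 1:1) | Cc1ccc(cc1)S(=O)(=O)N/N=C/[C@]1(C)[C@@H]2CCC3(OCCO3)CC2=CC[C@H]1C.Cc1ccc(cc1)S(=O)(=O)N/N=C/[C@@]1(C)[C@H]2CCC3(OCCO3)CC2=CC[C@@H]1C
F3 | step 11 | 5-(hydroxymethyl) analogue of 7 (neopentyl alcohol) | OC[C@]1(C)[C@@H]2CCC3(OCCO3)CC2=CC[C@H]1C
F4 | step 11 | 5-(iodomethyl) analogue of 7 (neopentyl iodide) | IC[C@]1(C)[C@@H]2CCC3(OCCO3)CC2=CC[C@H]1C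
F5 | step 11 | alkylzinc chloride from F4 | Cl[Zn]C[C@]1(C)[C@@H]2CCC3(OCCO3)CC2=CC[C@H]1C
F6 | step 13 | enol triflate of 21 (C2=C3) | COc1cc(C)c(O[Si](C)(C)C(C)(C)C)c(C[C@]2(C)[C@@H]3CC=C(OS(=O)(=O)C(F)(F)F)[C@@H](CCC(=O)OC)[C@]3(C)CC[C@H]2C)c1
F7 | step 13 | 2-isopropenyl 2,3-ene diene from F6 | COc1cc(C)c(O[Si](C)(C)C(C)(C)C)c(C[C@]2(C)[C@@H]3CC=C(C(C)=C)[C@@H](CCC(=O)OC)[C@]3(C)CC[C@H]2C)c1
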